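# Proposed total synthesis of agrimol F by Danheiser benzannulation on the bridging carbon

## Analysis of the target

Agrimol F is an achiral trimeric acylphloroglucinol in which a central butanoylphloroglucinol (ring B) is joined through two methylene bridges to ring A, which carries an acetyl group, and to ring C, which carries a butanoyl group. Ring atoms are written with the ring letter after the locant: ring B has the butanoyl group at C-1B, hydroxyls at C-2B, C-4B and C-6B, the bridge to ring A at C-3B and the bridge to ring C at C-5B, while rings A and C each have the bridging methylene at C-1, hydroxyls at C-2 and C-6, methyl at C-3, methoxy at C-4 and the acyl group at C-5. There is no stereocentre, so no stereochemical relationship has to be set, and the stereocentres that appear in intermediates are racemic and are erased again. The sensitive elements are the seven free phenols, the three chelated aryl ketones and, above all, the two diarylmethane bridges between phloroglucinol rings, which base and strong acid cleave and redistribute through quinone methides. The synthesis is hard because rings A and C differ only in the length of the acyl chain and must still be told apart, and because every late step has to spare the bridges. It is hard also because the methoxy group sits ortho to the acyl group and beside the C-methyl group, whereas O-methylation of an acylphloroglucinol goes para to the ketone and C-methylation goes between two hydroxyls, so that classical alkylation leads to the wrong isomer. The strategy rests on ring A, in which C-6A (OH), C-1A (bridge), C-2A (O), C-3A (CH3), C-4A (OCH3) and C-5A form a 1,3,5-trioxygenated benzene. Taken in this order, these atoms map onto the carbonyl carbon of a cyclobutenone, the two carbons of an ynol ether and the remaining three carbons of 3-methoxy-2-methylcyclobutenone.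

## Retrosynthetic reasoning

**Second bridge, 35 to 22 and 33.** The target 35 is cut at the bond between C-5B and the methylene group of ring C. This is the only place where the cut gives two partners with a single possible union: C-5B is the only unsubstituted aromatic carbon of the ring A–ring B unit 22, and the ring C unit 33 has none. The methylene carbon stays on ring C because that ring can be made with its benzylic carbon already attached. The forward reaction has to ionise the benzylic methyl ether of 33 to quinone methide 34 and let 22 capture it, with no protecting group left to remove afterwards.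

**Butanoyl group of ring B, 22 to 19.** 22 is traced through 21 and 20 back to 19 by removing the butanoyl group at C-1B and restoring three benzyl ethers and one silyl ether. The acyl bond is cut at this stage because ring A of 19 is fully substituted and the two open positions of ring B are related by the mirror plane through C-3B and C-6B. Mono-acylation can therefore give only one ketone. Acylating the benzyl ether rather than the free phloroglucinol avoids O-acylation of ring B. The silyl ether at C-2A protects the only unchelated phenol.

**Acetyl group of ring A, 19 to 16.** 19 is traced through 18 and 17 back to phenol 16 by cutting the bond between C-5A and the acetyl carbon. The handle is the free hydroxyl at C-6A that the ring construction leaves behind. Esterification followed by acid-promoted acyl migration was set aside because ring B of 16 is as nucleophilic as C-5A and carries acid-labile benzyl ethers. The acetyl group is instead built in three mild steps that only a free phenol can direct: phenoxide-directed ortho-formylation, addition of a methyl nucleophile and oxidation. The gain is complete selectivity for ring A over ring B.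

**Ring A, 16 to 11 and 6 (key disconnection).** Ring A of 16 is cut at three bonds: C-1A–C-6A, C-2A–C-3A and C-5A–C-6A. This gives silyl ynol ether 11, which carries ring B on its propargylic carbon, and cyclobutenone 6. The cut removes all five substituents of ring A at once, including the bridging methylene and the methoxy group beside the methyl group. No other disconnection of the ring does this. The forward reaction has to open 6 to vinylketene 12, add it to the ynol ether with one regiochemistry and close the ring.

**Ynol ether, 11 to 7.** 11 is traced to ester 9 through ynolate 10, so the alkyne carbon bearing oxygen is the former ester carbonyl and the other alkyne carbon is added as a one-carbon unit. 9 comes from bromide 8 by cross-coupling with an acetate enolate, and 8 from 7 by bromination. The precursor is reached in three steps.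

**Cyclobutenone, 6 to 1 and 2.** 6 is the methyl enol ether of dione 5. 5 arises by hydrolysis of cyclobutenone 4, the cycloadduct of methylketene 3 (from 1) and 2. The detour through 5 is needed because the cycloaddition places the methyl group on the saturated carbon. Enolisation of 5 moves the double bond to the methyl-bearing carbon.

**Ring C unit, 33 to 23 and 6.** 33 is traced through 32, 31 and 30 back to phenol 29 by the same three-step construction of the acyl group, here with a propyl nucleophile. 29 is cut exactly as ring A was, to cyclobutenone 6 and ynol ether 25, which comes from ester 23 through ynolate 24. Reusing the ring construction fixes the methoxy and methyl groups of ring C as well, and supplies the benzylic carbon as a methoxymethyl group.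

## Alternatives that were turned down

**Alternative 1:** The disconnection is the C-1C–C-2C bond of ring C. Compound A1, which is the target without the butanoyl group at C-5C, is traced back to pyrone A2, in which a 4-methoxy-3-methyl-2-pyrone ring hangs on C-5B through a two-carbon tether. In the forward sense an alkoxide base opens the lactone of A2, and the enolate of the ketone so formed, at the tether carbon next to the former pyrone ring, attacks the liberated ester. Ring C then forms as a carbocycle directly on the bridge and A2 becomes A1.

- For it: the methyl and methoxy groups of ring C are fixed by the pyrone of A2, and the second bridge is never made by a reversible benzylation. On bridge security it is stronger than the chosen route, whose last step is exactly such a benzylation.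
- Against it: the ring transformation needs alkoxide and heat on A2, a substrate that already holds the ring A–ring B bridge and two enolisable aryl ketones. The bridge can fragment under these conditions, and the acetyl and butanoyl enolates compete for the ester.
- Against it: A1 still lacks the butanoyl group at C-5C. It would have to be introduced by electrophilic acylation of the complete, unprotected trimer.
- Against it: it leaves ring A, which has the same substitution problem, unaddressed.
- Comparison: the chosen strategy offers one neutral, thermal reaction that sets the pattern of both outer rings before any polyphenol or bridge exists, and all three acyl groups are in place before the trimer is assembled.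

**Alternative 2:** The disconnection removes the acetyl group and the oxygen at C-6A together. Ketone A3 is traced back to aryne A5, generated from silylaryl triflate A4 with CsF, and acetic acid A6. The carboxylate adds at C-6A, the aryne carbon remote from the methoxy group, and the aryl anion formed at C-5A takes the acetyl group over from oxygen.

- For it: acetyl and hydroxyl enter in one operation, with regiochemistry set by the inductive effect of the methoxy group. The chosen route needs three steps for the same acetyl group, so the alternative is clearly stronger on this point.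
- Against it: it only decorates a ring that must already carry the methoxy group beside the methyl group and a separately protected oxygen at C-2A. A4 is a pentasubstituted arene whose preparation is the unsolved part.
- Against it: C-1A stays unsubstituted in A3, so both bridges would have to be made later by benzylation between two nearly identical outer rings.
- Comparison: the chosen strategy spends more steps on the acyl group. In exchange it builds the ring with all five substituents, including the bridging methylene, from two simple fragments.

**Alternative 3:** The disconnection cuts both aryl–methylene bonds at ring B. Bromo-iodo ketone A8 is coupled in one flask, with Pd(OAc)2 and SPhos, first at the C–I bond with benzylzinc chloride A9 (ring A) and then at the C–Br bond with benzylzinc chloride A10 (ring C). The product is hepta-O-benzyl agrimol F A7.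

- For it: it is the most convergent plan. Both bridges are made irreversibly under neutral conditions, and the order of halogen reactivity distinguishes rings A and C without any ambiguity. On convergence and bridge security it is stronger than the chosen route.
- Against it: each coupling joins a hexasubstituted ring, at a carbon flanked by two benzyloxy groups, to a benzylzinc reagent that is itself flanked by two benzyloxy groups. The second coupling must occur at a hindered, electron-rich C–Br bond.
- Against it: A9 and A10 presuppose the fully substituted outer rings, so the methoxy and methyl pattern is again left to classical chemistry.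
- Against it: seven benzyl ethers have to be removed beside three aryl ketones.
- Comparison: the chosen strategy is longer and ends with a more delicate bond formation, but it is the only one of the four that constructs the outer rings instead of assuming them.

Key step: step 7

Assumption: compounds 7, 2 (as a solution in hexanes), 23 and the zinc reagent of step 5 are treated as purchasable; the chiral intermediates 4, 13, 18, 26 and 31 are racemic and lose their stereocentre on the way to the achiral target.

## Route

Step 1
Reactants: 1 propanoyl chloride; 2 ethoxyethyne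
Product: 4 (±)-3-ethoxy-4-methylcyclobut-2-en-1-one, via methylketene 3 (not isolated)
Conditions: Et3N, Et2O, 0 → 23 °C (slow addition of 1 to 2)
Reagents that add atoms: none
Why: Dehydrochlorination of 1 gives methylketene 3, which adds to the electron-rich alkyne in a regioselective ketene–alkyne [2+2] cycloaddition (ketene carbonyl carbon to the unsubstituted alkyne carbon). The stereocentre is formed as a racemate and disappears in step 2.

Step 2
Reactants: 4 (±)-3-ethoxy-4-methylcyclobut-2-en-1-one
Product: 5 3-hydroxy-2-methylcyclobut-2-en-1-one (enol of 2-methylcyclobutane-1,3-dione)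
Conditions: 1 M aq. HCl, THF, 0 → 23 °C
Reagents that add atoms: water, O
Why: Acid hydrolysis of a vinylogous ester. The dione settles as the conjugated, more substituted enol, which moves the double bond to the methyl-bearing carbon.

Step 3
Reactants: 5 3-hydroxy-2-methylcyclobut-2-en-1-one
Product: 6 3-methoxy-2-methylcyclobut-2-en-1-one
Conditions: Me3SiCHN2, MeOH/Et2O, 0 °C
Reagents that add atoms: trimethylsilyldiazomethane, C[Si](C)(C)C=[N+]=[N-]
Why: O-Methylation of a strongly acidic vinylogous acid by diazomethane released from the silyl reagent in methanol. The two oxygens of the anion are equivalent, so only one enol ether can form.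

Step 4
Reactants: 7 1,3,5-tris(benzyloxy)benzene
Product: 8 1,3,5-tris(benzyloxy)-2-bromobenzene
Conditions: NBS (1.0 equiv), CH2Cl2, −78 → 0 °C
Reagents that add atoms: N-bromosuccinimide, O=C1CCC(=O)N1Br
Why: Electrophilic aromatic bromination of a trialkoxybenzene. The three open positions are equivalent and one equivalent of reagent at low temperature should stop at the monobromide.

Step 5
Reactants: 8 1,3,5-tris(benzyloxy)-2-bromobenzene
Product: 9 ethyl 2-[2,4,6-tris(benzyloxy)phenyl]acetate
Conditions: BrZnCH2CO2Et, Pd2(dba)3 (2 mol%), XPhos (8 mol%), THF, 65 °C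
Reagents that add atoms: (2-ethoxy-2-oxoethyl)zinc bromide, CCOC(=O)C[Zn]Br
Why: Palladium-catalysed α-arylation of an ester zinc enolate (Negishi-type coupling of a Reformatsky reagent). The bulky biarylphosphine supports oxidative addition to the hindered, electron-rich bromide, and the neutral zinc enolate avoids Claisen condensation.

Step 6
Reactants: 9 ethyl 2-[2,4,6-tris(benzyloxy)phenyl]acetate
Product: 11 triisopropyl({3-[2,4,6-tris(benzyloxy)phenyl]prop-1-yn-1-yl}oxy)silane, via lithium ynolate 10 (not isolated)
Conditions: CH2Br2, LiTMP (lithium 2,2,6,6-tetramethylpiperidide), THF, −78 °C; n-BuLi, −78 → 25 °C; i-Pr3SiCl, 0 → 25 °C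
Reagents that add atoms: dibromomethane, BrCBr; chlorotriisopropylsilane, CC(C)[Si](Cl)(C(C)C)C(C)C
Why: Kowalski ynolate formation: LiCHBr2 adds to the ester, and bromine–lithium exchange followed by a 1,2-shift of the arylmethyl group gives ynolate 10. The bulky silyl chloride then silylates on oxygen.

Step 7
Reactants: 11 triisopropyl({3-[2,4,6-tris(benzyloxy)phenyl]prop-1-yn-1-yl}oxy)silane; 6 3-methoxy-2-methylcyclobut-2-en-1-one
Product: 16 5-methoxy-4-methyl-2-{[2,4,6-tris(benzyloxy)phenyl]methyl}-3-[(triisopropylsilyl)oxy]phenol, via vinylketene 12 (not isolated), via vinylcyclobutenone 13 (not isolated), via dienylketene 14 (not isolated), via cyclohexadienone 15 (not isolated)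
Conditions: 6 (1.3 equiv), toluene (0.5 M), sealed tube, 80 → 120 °C
Reagents that add atoms: none
Why: This is a Danheiser benzannulation of a cyclobutenone with a silyl ynol ether, the closest known reaction type being the formation of resorcinol monosilyl ethers from cyclobutenones and siloxyalkynes. Heating opens 6 by four-electron electrocyclic ring opening to vinylketene 12, whose ketene C=C bond adds to the ynol ether in a [2+2] cycloaddition. The alkyne carbon remote from oxygen bonds to the ketene carbonyl carbon (C-1A–C-6A) and the silyloxy-bearing carbon bonds to the ketene α-carbon (C-2A–C-3A), giving 13. A second four-electron ring opening gives dienylketene 14, and ring A is closed between C-5A and C-6A by thermal disrotatory six-electron electrocyclisation; tautomerisation of 15 gives the phenol. The quaternary centre of 13 is transient and no stereocentre remains. The step needs one regiochemistry of the ketene–alkyne cycloaddition, which is secured by the polarisation of the two partners: the ynol ether is nucleophilic at the carbon remote from oxygen and the ketene is electrophilic at its carbonyl carbon. It also needs the cycloaddition to outrun dimerisation of 12, which a concentrated solution of the electron-rich alkyne favours. The positions of the free hydroxyl, the bridge, the silyl ether, the methyl and the methoxy group then follow from connectivity alone.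

Step 8
Reactants: 16 5-methoxy-4-methyl-2-{[2,4,6-tris(benzyloxy)phenyl]methyl}-3-[(triisopropylsilyl)oxy]phenol
Product: 17 2-hydroxy-6-methoxy-5-methyl-3-{[2,4,6-tris(benzyloxy)phenyl]methyl}-4-[(triisopropylsilyl)oxy]benzaldehyde
Conditions: MgCl2, Et3N, (CH2O)n, MeCN, 80 °C
Reagents that add atoms: paraformaldehyde (as formaldehyde), C=O
Why: Casnati–Skattebøl ortho-formylation: the magnesium phenoxide of the C-6A hydroxyl delivers formaldehyde to its only free ortho position, C-5A, and a second equivalent of formaldehyde accepts hydride. Ring B has no free phenol and is not touched.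

Step 9
Reactants: 17 2-hydroxy-6-methoxy-5-methyl-3-{[2,4,6-tris(benzyloxy)phenyl]methyl}-4-[(triisopropylsilyl)oxy]benzaldehyde
Product: 18 (±)-2-(1-hydroxyethyl)-3-methoxy-4-methyl-6-{[2,4,6-tris(benzyloxy)phenyl]methyl}-5-[(triisopropylsilyl)oxy]phenol
Conditions: MeMgBr (3 equiv), THF, 0 → 23 °C
Reagents that add atoms: methylmagnesium bromide, C[Mg]Br
Why: Grignard addition to the aldehyde after deprotonation of the phenol. The carbinol stereocentre is racemic and is removed in step 10; the crude alcohol is used directly.

Step 10
Reactants: 18 (±)-2-(1-hydroxyethyl)-3-methoxy-4-methyl-6-{[2,4,6-tris(benzyloxy)phenyl]methyl}-5-[(triisopropylsilyl)oxy]phenol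
Product: 19 1-{2-hydroxy-6-methoxy-5-methyl-3-{[2,4,6-tris(benzyloxy)phenyl]methyl}-4-[(triisopropylsilyl)oxy]phenyl}ethan-1-one
Conditions: MnO2, CH2Cl2, 23 °C
Reagents that add atoms: none
Why: Oxidation of a benzylic alcohol with MnO2 under neutral conditions. Benzyl ethers, the silyl ether and the bridge are inert, and the product is stabilised as the chelated ortho-hydroxy ketone.

Step 11
Reactants: 19 1-{2-hydroxy-6-methoxy-5-methyl-3-{[2,4,6-tris(benzyloxy)phenyl]methyl}-4-[(triisopropylsilyl)oxy]phenyl}ethan-1-one
Product: 20 1-{3-{[3-acetyl-2-hydroxy-4-methoxy-5-methyl-6-[(triisopropylsilyl)oxy]phenyl]methyl}-2,4,6-tris(benzyloxy)phenyl}butan-1-one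
Conditions: PrCO2H, (CF3CO)2O, CH2Cl2, 0 → 23 °C; then aq. NaHCO3/MeOH
Reagents that add atoms: butanoic acid, CCCC(O)=O
Why: Friedel–Crafts acylation of a trialkoxybenzene by a carboxylic trifluoroacetic mixed anhydride, without a metal Lewis acid. Ring A has no open position, the two open positions of ring B are equivalent, and the first acyl group deactivates the ring towards a second.

Step 12
Reactants: 20 1-{3-{[3-acetyl-2-hydroxy-4-methoxy-5-methyl-6-[(triisopropylsilyl)oxy]phenyl]methyl}-2,4,6-tris(benzyloxy)phenyl}butan-1-one
Product: 21 1-{3-[(3-acetyl-2,6-dihydroxy-4-methoxy-5-methylphenyl)methyl]-2,4,6-tris(benzyloxy)phenyl}butan-1-one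
Conditions: Bu4NF, AcOH, THF, 0 °C
Reagents that add atoms: none
Why: Fluoride cleavage of an aryl silyl ether. The acetic acid buffer keeps the medium from becoming basic enough to touch the bridge.

Step 13
Reactants: 21 1-{3-[(3-acetyl-2,6-dihydroxy-4-methoxy-5-methylphenyl)methyl]-2,4,6-tris(benzyloxy)phenyl}butan-1-one
Product: 22 1-{3-[(3-acetyl-2,6-dihydroxy-4-methoxy-5-methylphenyl)methyl]-2,4,6-trihydroxyphenyl}butan-1-one
Conditions: H2 (1 atm), 10% Pd/C, EtOAc/MeOH, 23 °C
Reagents that add atoms: none
Why: Hydrogenolysis of three aryl benzyl ethers. The chelated aryl ketones and the diarylmethane are inert at one atmosphere and ambient temperature.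

Step 14
Reactants: 23 ethyl 2-methoxyacetate
Product: 25 triisopropyl[(3-methoxyprop-1-yn-1-yl)oxy]silane, via lithium ynolate 24 (not isolated)
Conditions: CH2Br2, LiTMP (lithium 2,2,6,6-tetramethylpiperidide), THF, −78 °C; n-BuLi, −78 → 25 °C; i-Pr3SiCl, 0 → 25 °C
Reagents that add atoms: dibromomethane, BrCBr; chlorotriisopropylsilane, CC(C)[Si](Cl)(C(C)C)C(C)C
Why: Kowalski ynolate formation and O-silylation as in step 6. Loss of methoxide from 24 would have to create a cumulated ketene and is therefore expected to be slow.

Step 15
Reactants: 25 triisopropyl[(3-methoxyprop-1-yn-1-yl)oxy]silane; 6 3-methoxy-2-methylcyclobut-2-en-1-one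
Product: 29 5-methoxy-2-(methoxymethyl)-4-methyl-3-[(triisopropylsilyl)oxy]phenol, via vinylcyclobutenone 26 (not isolated), via dienylketene 27 (not isolated), via cyclohexadienone 28 (not isolated)
Conditions: 6 (1.3 equiv), toluene (0.5 M), sealed tube, 80 → 120 °C
Reagents that add atoms: none
Why: The same Danheiser benzannulation as in step 7, with the same regiochemical control: 6 opens again to vinylketene 12, which adds to ynol ether 25 before the second ring opening, six-electron closure and tautomerisation. It gives ring C with its benzylic carbon, free C-6C hydroxyl, methyl and methoxy groups in place.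

Step 16
Reactants: 29 5-methoxy-2-(methoxymethyl)-4-methyl-3-[(triisopropylsilyl)oxy]phenol
Product: 30 2-hydroxy-6-methoxy-3-(methoxymethyl)-5-methyl-4-[(triisopropylsilyl)oxy]benzaldehyde
Conditions: MgCl2, Et3N, (CH2O)n, MeCN, 80 °C
Reagents that add atoms: paraformaldehyde (as formaldehyde), C=O
Why: Casnati–Skattebøl ortho-formylation at C-5C, the only free position ortho to the free phenol. The basic, Lewis-acid-free conditions leave the benzylic methyl ether intact.

Step 17
Reactants: 30 2-hydroxy-6-methoxy-3-(methoxymethyl)-5-methyl-4-[(triisopropylsilyl)oxy]benzaldehyde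
Product: 31 (±)-2-(1-hydroxybutyl)-3-methoxy-6-(methoxymethyl)-4-methyl-5-[(triisopropylsilyl)oxy]phenol
Conditions: n-PrMgBr (3 equiv), THF, 0 → 23 °C
Reagents that add atoms: propylmagnesium bromide, CCC[Mg]Br
Why: Grignard addition to the aldehyde after deprotonation of the phenol. The racemic carbinol centre is removed in step 18.

Step 18
Reactants: 31 (±)-2-(1-hydroxybutyl)-3-methoxy-6-(methoxymethyl)-4-methyl-5-[(triisopropylsilyl)oxy]phenol
Product: 32 1-{2-hydroxy-6-methoxy-3-(methoxymethyl)-5-methyl-4-[(triisopropylsilyl)oxy]phenyl}butan-1-one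
Conditions: MnO2, CH2Cl2, 23 °C
Reagents that add atoms: none
Why: Neutral oxidation of the benzylic alcohol with MnO2 to the chelated ortho-hydroxy ketone. The benzylic ether and the silyl ether are not affected.

Step 19
Reactants: 32 1-{2-hydroxy-6-methoxy-3-(methoxymethyl)-5-methyl-4-[(triisopropylsilyl)oxy]phenyl}butan-1-one
Product: 33 1-[2,4-dihydroxy-6-methoxy-3-(methoxymethyl)-5-methylphenyl]butan-1-one
Conditions: Bu4NF, AcOH, THF, 0 °C
Reagents that add atoms: none
Why: Buffered fluoride cleavage of the aryl silyl ether. Ring C has no free ring position, so the product cannot condense with itself through carbon.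

Step 20
Reactants: 22 1-{3-[(3-acetyl-2,6-dihydroxy-4-methoxy-5-methylphenyl)methyl]-2,4,6-trihydroxyphenyl}butan-1-one; 33 1-[2,4-dihydroxy-6-methoxy-3-(methoxymethyl)-5-methylphenyl]butan-1-one
Product: 35 agrimol F, via quinone methide 34 (not isolated)
Conditions: 22 (1.2 equiv), TsOH·H2O (10 mol%), MeCN, 40 °C
Reagents that add atoms: none
Why: Acid-catalysed loss of methanol from the ortho-hydroxybenzyl ether gives quinone methide 34 (or its protonated form), which alkylates the acylphloroglucinol in a Friedel–Crafts reaction. C-5B is the only unsubstituted aromatic carbon in either partner, so only one C–C bond can form.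

## Compound list

1 | propanoyl chloride | CCC(Cl)=O | starting material
2 | ethoxyethyne (ethoxyacetylene) | CCOC#C | starting material
3 | methylketene (prop-1-en-1-one) | CC=C=O | intermediate (not isolated)
4 | (±)-3-ethoxy-4-methylcyclobut-2-en-1-one | CCOC1=CC(=O)C1C | intermediate
5 | 3-hydroxy-2-methylcyclobut-2-en-1-one (enol of 2-methylcyclobutane-1,3-dione) | CC1=C(O)CC1=O | intermediate
6 | 3-methoxy-2-methylcyclobut-2-en-1-one | COC1=C(C)C(=O)C1 | intermediate
7 | 1,3,5-tris(benzyloxy)benzene | c1ccc(COc2cc(OCc3ccccc3)cc(OCc3ccccc3)c2)cc1 | starting material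
8 | 1,3,5-tris(benzyloxy)-2-bromobenzene | Brc1c(OCc2ccccc2)cc(OCc2ccccc2)cc1OCc1ccccc1 | intermediate
9 | ethyl 2-[2,4,6-tris(benzyloxy)phenyl]acetate | CCOC(=O)Cc1c(OCc2ccccc2)cc(OCc2ccccc2)cc1OCc1ccccc1 | intermediate
10 | lithium 3-[2,4,6-tris(benzyloxy)phenyl]prop-1-yn-1-olate | [Li+].[O-]C#CCc1c(OCc2ccccc2)cc(OCc2ccccc2)cc1OCc1ccccc1 | intermediate (not isolated)
11 | triisopropyl({3-[2,4,6-tris(benzyloxy)phenyl]prop-1-yn-1-yl}oxy)silane | CC(C)[Si](OC#CCc1c(OCc2ccccc2)cc(OCc2ccccc2)cc1OCc1ccccc1)(C(C)C)C(C)C | intermediate
12 | 3-methoxy-2-methylbuta-1,3-dien-1-one | C=C(OC)C(C)=C=O | intermediate (not isolated)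
13 | (±)-4-(1-methoxyethenyl)-4-methyl-2-{[2,4,6-tris(benzyloxy)phenyl]methyl}-3-[(triisopropylsilyl)oxy]cyclobut-2-en-1-one | C=C(OC)C1(C)C(=O)C(Cc2c(OCc3ccccc3)cc(OCc3ccccc3)cc2OCc2ccccc2)=C1O[Si](C(C)C)(C(C)C)C(C)C | intermediate (not isolated)
14 | (3E)-5-methoxy-4-methyl-2-{[2,4,6-tris(benzyloxy)phenyl]methyl}-3-[(triisopropylsilyl)oxy]hexa-1,3,5-trien-1-one | C=C(OC)/C(C)=C(\C(Cc1c(OCc2ccccc2)cc(OCc2ccccc2)cc1OCc1ccccc1)=C=O)O[Si](C(C)C)(C(C)C)C(C)C | intermediate (not isolated)
15 | 5-methoxy-4-methyl-2-{[2,4,6-tris(benzyloxy)phenyl]methyl}-3-[(triisopropylsilyl)oxy]cyclohexa-2,4-dien-1-one | COC1=C(C)C(O[Si](C(C)C)(C(C)C)C(C)C)=C(Cc2c(OCc3ccccc3)cc(OCc3ccccc3)cc2OCc2ccccc2)C(=O)C1 | intermediate (not isolated)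
16 | 5-methoxy-4-methyl-2-{[2,4,6-tris(benzyloxy)phenyl]methyl}-3-[(triisopropylsilyl)oxy]phenol | Cc1c(O[Si](C(C)C)(C(C)C)C(C)C)c(Cc2c(OCc3ccccc3)cc(OCc3ccccc3)cc2OCc2ccccc2)c(O)cc1OC | intermediate
17 | 2-hydroxy-6-methoxy-5-methyl-3-{[2,4,6-tris(benzyloxy)phenyl]methyl}-4-[(triisopropylsilyl)oxy]benzaldehyde | Cc1c(O[Si](C(C)C)(C(C)C)C(C)C)c(Cc2c(OCc3ccccc3)cc(OCc3ccccc3)cc2OCc2ccccc2)c(O)c(C=O)c1OC | intermediate
18 | (±)-2-(1-hydroxyethyl)-3-methoxy-4-methyl-6-{[2,4,6-tris(benzyloxy)phenyl]methyl}-5-[(triisopropylsilyl)oxy]phenol | Cc1c(O[Si](C(C)C)(C(C)C)C(C)C)c(Cc2c(OCc3ccccc3)cc(OCc3ccccc3)cc2OCc2ccccc2)c(O)c(C(C)O)c1OC | intermediate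
19 | 1-{2-hydroxy-6-methoxy-5-methyl-3-{[2,4,6-tris(benzyloxy)phenyl]methyl}-4-[(triisopropylsilyl)oxy]phenyl}ethan-1-one | Cc1c(O[Si](C(C)C)(C(C)C)C(C)C)c(Cc2c(OCc3ccccc3)cc(OCc3ccccc3)cc2OCc2ccccc2)c(O)c(C(C)=O)c1OC | intermediate
20 | 1-{3-{[3-acetyl-2-hydroxy-4-methoxy-5-methyl-6-[(triisopropylsilyl)oxy]phenyl]methyl}-2,4,6-tris(benzyloxy)phenyl}butan-1-one | CCCC(=O)c1c(OCc2ccccc2)cc(OCc2ccccc2)c(Cc2c(O)c(C(C)=O)c(OC)c(C)c2O[Si](C(C)C)(C(C)C)C(C)C)c1OCc1ccccc1 | intermediate
21 | 1-{3-[(3-acetyl-2,6-dihydroxy-4-methoxy-5-methylphenyl)methyl]-2,4,6-tris(benzyloxy)phenyl}butan-1-one | CCCC(=O)c1c(OCc2ccccc2)cc(OCc2ccccc2)c(Cc2c(O)c(C)c(OC)c(C(C)=O)c2O)c1OCc1ccccc1 | intermediate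
22 | 1-{3-[(3-acetyl-2,6-dihydroxy-4-methoxy-5-methylphenyl)methyl]-2,4,6-trihydroxyphenyl}butan-1-one | CCCC(=O)c1c(O)cc(O)c(Cc2c(O)c(C)c(OC)c(C(C)=O)c2O)c1O | intermediate
23 | ethyl 2-methoxyacetate | CCOC(=O)COC | starting material
24 | lithium 3-methoxyprop-1-yn-1-olate | [Li+].[O-]C#CCOC | intermediate (not isolated)
25 | triisopropyl[(3-methoxyprop-1-yn-1-yl)oxy]silane | COCC#CO[Si](C(C)C)(C(C)C)C(C)C | intermediate
26 | (±)-4-(1-methoxyethenyl)-2-(methoxymethyl)-4-methyl-3-[(triisopropylsilyl)oxy]cyclobut-2-en-1-one | C=C(OC)C1(C)C(=O)C(COC)=C1O[Si](C(C)C)(C(C)C)C(C)C | intermediate (not isolated)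
27 | (3E)-5-methoxy-2-(methoxymethyl)-4-methyl-3-[(triisopropylsilyl)oxy]hexa-1,3,5-trien-1-one | C=C(OC)/C(C)=C(\C(COC)=C=O)O[Si](C(C)C)(C(C)C)C(C)C | intermediate (not isolated)
28 | 5-methoxy-2-(methoxymethyl)-4-methyl-3-[(triisopropylsilyl)oxy]cyclohexa-2,4-dien-1-one | COCC1=C(O[Si](C(C)C)(C(C)C)C(C)C)C(C)=C(OC)CC1=O | intermediate (not isolated)
29 | 5-methoxy-2-(methoxymethyl)-4-methyl-3-[(triisopropylsilyl)oxy]phenol | COCc1c(O)cc(OC)c(C)c1O[Si](C(C)C)(C(C)C)C(C)C | intermediate
30 | 2-hydroxy-6-methoxy-3-(methoxymethyl)-5-methyl-4-[(triisopropylsilyl)oxy]benzaldehyde | COCc1c(O)c(C=O)c(OC)c(C)c1O[Si](C(C)C)(C(C)C)C(C)C | intermediate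
31 | (±)-2-(1-hydroxybutyl)-3-methoxy-6-(methoxymethyl)-4-methyl-5-[(triisopropylsilyl)oxy]phenol | CCCC(O)c1c(O)c(COC)c(O[Si](C(C)C)(C(C)C)C(C)C)c(C)c1OC | intermediate
32 | 1-{2-hydroxy-6-methoxy-3-(methoxymethyl)-5-methyl-4-[(triisopropylsilyl)oxy]phenyl}butan-1-one | CCCC(=O)c1c(O)c(COC)c(O[Si](C(C)C)(C(C)C)C(C)C)c(C)c1OC | intermediate
33 | 1-[2,4-dihydroxy-6-methoxy-3-(methoxymethyl)-5-methylphenyl]butan-1-one | CCCC(=O)c1c(O)c(COC)c(O)c(C)c1OC | intermediate
34 | 4-butanoyl-3-hydroxy-5-methoxy-6-methyl-2-methylidenecyclohexa-3,5-dien-1-one | C=C1C(=O)C(C)=C(OC)C(C(=O)CCC)=C1O | intermediate (not isolated)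
35 | agrimol F, 1-{3-[(3-acetyl-2,6-dihydroxy-4-methoxy-5-methylphenyl)methyl]-5-[(3-butanoyl-2,6-dihydroxy-4-methoxy-5-methylphenyl)methyl]-2,4,6-trihydroxyphenyl}butan-1-one | CCCC(=O)c1c(O)c(Cc2c(O)c(C)c(OC)c(C(C)=O)c2O)c(O)c(Cc2c(O)c(C)c(OC)c(C(=O)CCC)c2O)c1O | target

## Step count and least certain steps

Total step count: 20.

Longest linear sequence: 11 steps (steps 1–3, 7–13 and 20; the branch through steps 4–6 is equally long).

**Step 7 (key step; step 15 runs the same reaction and shares the risk).** The most likely failure is slow electrocyclic opening of cyclobutenone 6, because its enol ether is conjugated with the carbonyl group. At the temperature then required, dimerisation of the vinylketene, acylation of the product phenol by the ketene and thermal decay of the ynol ether can overtake the cycloaddition. In step 7 the trisubstituted benzyl group may slow the cycloaddition further. The fallback changes the source of the vinylketene to a diazo ketone (photochemical Wolff rearrangement, the diazo ketone variant of the benzannulation). It sets out from 11 and comes back at 16. Methyl vinyl ether is lithiated with t-BuLi to (1-methoxyethenyl)lithium F1, which is acylated by N-methoxy-N-methylpropanamide to 2-methoxypent-1-en-3-one F2. Deacylative diazo transfer (LiN(SiMe3)2 and CF3CO2CH2CF3, then MsN3 and Et3N) gives 4-diazo-2-methoxypent-1-en-3-one F3. Irradiation of F3 in the presence of 11 at ambient temperature releases 12 by loss of nitrogen and 1,2-shift of the alkenyl group, and gentle warming completes the cascade to 16. The same diazo ketone with 25 would give 29.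

**Step 6.** The most likely failure is deprotonation of the arylacetic ester at its benzylic α-carbon by LiCHBr2 or the amide base in place of addition to the carbonyl group, which returns 9. Lithiation of the ring or of a benzyl ether by the excess alkyllithium is a second possibility. The fallback reaches the ynolate by oxidation of an acetylide and needs no ester. It sets out from 8 and comes back at 11. Bromine–lithium exchange (n-BuLi, THF, −78 °C) gives [2,4,6-tris(benzyloxy)phenyl]lithium F4. Copper-catalysed substitution of 3-bromo-1-(trimethylsilyl)prop-1-yne gives trimethyl{3-[2,4,6-tris(benzyloxy)phenyl]prop-1-yn-1-yl}silane F5. K2CO3 in methanol removes the silyl group to give 1,3,5-tris(benzyloxy)-2-(prop-2-yn-1-yl)benzene F6. Deprotonation with n-BuLi gives {3-[2,4,6-tris(benzyloxy)phenyl]prop-1-yn-1-yl}lithium F7. Lithium tert-butyl peroxide oxidises F7 to ynolate 10, and silylation with i-Pr3SiOTf gives 11.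

**Step 14.** The most likely failure is loss of methoxide from the ynolate on warming, since the methoxy group is β to the carbanionic carbon; silylation on carbon is a lesser risk. The fallback uses an amino group, a much poorer leaving group, on the propargylic carbon and restores the ether after the ring is made. It sets out from 6 and comes back at 29. Ethyl N,N-dibenzylglycinate is taken through the ynolate sequence of step 14 to N,N-dibenzyl-3-[(triisopropylsilyl)oxy]prop-2-yn-1-amine F8. Benzannulation with 6 gives 2-[(dibenzylamino)methyl]-5-methoxy-4-methyl-3-[(triisopropylsilyl)oxy]phenol F9. Heating F9 in methanol exchanges the amine for methoxide through the quinone methide and gives 29.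

**Step 11.** The most likely failures are acid-induced loss of a benzyl ether next to the new ketone, ipso attack at C-3B with cleavage of the bridge, and O-acylation of the chelated phenol. The fallback acylates the free phloroglucinol ring with a nitrile (Hoesch reaction). It sets out from 19 and comes back at 22. Buffered fluoride gives 1-{2,4-dihydroxy-6-methoxy-5-methyl-3-{[2,4,6-tris(benzyloxy)phenyl]methyl}phenyl}ethan-1-one F10. Hydrogenolysis gives 1-{2,4-dihydroxy-6-methoxy-5-methyl-3-[(2,4,6-trihydroxyphenyl)methyl]phenyl}ethan-1-one F11. Butanenitrile with ZnCl2 and HCl in ether gives 1-{3-[(3-acetyl-2,6-dihydroxy-4-methoxy-5-methylphenyl)methyl]-2,4,6-trihydroxyphenyl}butan-1-iminium chloride F12 at one of the two equivalent positions of ring B. Aqueous hydrolysis gives 22.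

**Step 20.** The most likely failure is acid-catalysed redistribution of the methylene bridges: ipso protonation of a phloroglucinol ring in 22 or in the product followed by expulsion of a hydroxybenzyl cation, which would lead to the symmetrical trimers beside the mixed one. Slow ionisation of the ether and reversible O-alkylation are lesser risks. The fallback generates the same quinone methide with fluoride at low temperature and without acid. It sets out from 32 and comes back at 35. Me3SiBr converts the benzylic methyl ether into 1-{3-(bromomethyl)-2-hydroxy-6-methoxy-5-methyl-4-[(triisopropylsilyl)oxy]phenyl}butan-1-one F13. Addition of Bu4NF at −78 °C in the presence of 22 removes the silyl group, and the phenoxide expels bromide to give 34, which 22 captures at C-5B to give 35.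

## Further compounds

F1 | step 7 | (1-methoxyethenyl)lithium | [Li]C(=C)OC
F2 | step 7 | 2-methoxypent-1-en-3-one | CCC(=O)C(=C)OC
F3 | step 7 | 4-diazo-2-methoxypent-1-en-3-one | CC(=[N+]=[N-])C(=O)C(=C)OC
F4 | step 6 | [2,4,6-tris(benzyloxy)phenyl]lithium | [Li]c1c(OCc2ccccc2)cc(OCc2ccccc2)cc1OCc1ccccc1
F5 | step 6 | trimethyl{3-[2,4,6-tris(benzyloxy)phenyl]prop-1-yn-1-yl}silane | C[Si](C)(C)C#CCc1c(OCc2ccccc2)cc(OCc2ccccc2)cc1OCc1ccccc1
F6 | step 6 | 1,3,5-tris(benzyloxy)-2-(prop-2-yn-1-yl)benzene | C#CCc1c(OCc2ccccc2)cc(OCc2ccccc2)cc1OCc1ccccc1
F7 | step 6 | {3-[2,4,6-tris(benzyloxy)phenyl]prop-1-yn-1-yl}lithium | [Li]C#CCc1c(OCc2ccccc2)cc(OCc2ccccc2)cc1OCc1ccccc1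
F8 | step 14 | N,N-dibenzyl-3-[(triisopropylsilyl)oxy]prop-2-yn-1-amine | CC(C)[Si](OC#CCN(Cc1ccccc1)Cc1ccccc1)(C(C)C)C(C)C
F9 | step 14 | 2-[(dibenzylamino)methyl]-5-methoxy-4-methyl-3-[(triisopropylsilyl)oxy]phenol | COc1cc(O)c(CN(Cc2ccccc2)Cc2ccccc2)c(O[Si](C(C)C)(C(C)C)C(C)C)c1C
F10 | step 11 | 1-{2,4-dihydroxy-6-methoxy-5-methyl-3-{[2,4,6-tris(benzyloxy)phenyl]methyl}phenyl}ethan-1-one | Cc1c(O)c(Cc2c(OCc3ccccc3)cc(OCc3ccccc3)cc2OCc2ccccc2)c(O)c(C(C)=O)c1OC
F11 | step 11 | 1-{2,4-dihydroxy-6-methoxy-5-methyl-3-[(2,4,6-trihydroxyphenyl)methyl]phenyl}ethan-1-one | Cc1c(O)c(Cc2c(O)cc(O)cc2O)c(O)c(C(C)=O)c1OC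
F12 | step 11 | 1-{3-[(3-acetyl-2,6-dihydroxy-4-methoxy-5-methylphenyl)methyl]-2,4,6-trihydroxyphenyl}butan-1-iminium chloride | CCCC(=[NH2+])c1c(O)cc(O)c(Cc2c(O)c(C)c(OC)c(C(C)=O)c2O)c1O.[Cl-]
F13 | step 20 | 1-{3-(bromomethyl)-2-hydroxy-6-methoxy-5-methyl-4-[(triisopropylsilyl)oxy]phenyl}butan-1-one | CCCC(=O)c1c(O)c(CBr)c(O[Si](C(C)C)(C(C)C)C(C)C)c(C)c1OC
A1 | alternative 1 | 1-{3-[(3-acetyl-2,6-dihydroxy-4-methoxy-5-methylphenyl)methyl]-5-[(2,6-dihydroxy-4-methoxy-3-methylphenyl)methyl]-2,4,6-trihydroxyphenyl}butan-1-one | CCCC(=O)c1c(O)c(Cc2c(O)cc(OC)c(C)c2O)c(O)c(Cc2c(O)c(C)c(OC)c(C(C)=O)c2O)c1O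
A2 | alternative 1 | 1-{3-[(3-acetyl-2,6-dihydroxy-4-methoxy-5-methylphenyl)methyl]-2,4,6-trihydroxy-5-[2-(4-methoxy-5-methyl-6-oxo-6H-pyran-2-yl)ethyl]phenyl}butan-1-one | CCCC(=O)c1c(O)c(CCc2cc(OC)c(C)c(=O)o2)c(O)c(Cc2c(O)c(C)c(OC)c(C(C)=O)c2O)c1O
A3 | alternative 2 | 1-[4-(benzyloxy)-6-hydroxy-2-methoxy-3-methylphenyl]ethan-1-one | CC(=O)c1c(O)cc(OCc2ccccc2)c(C)c1OC
A4 | alternative 2 | 5-(benzyloxy)-3-methoxy-4-methyl-2-(trimethylsilyl)phenyl trifluoromethanesulfonate | COc1c(C)c(OCc2ccccc2)cc(OS(=O)(=O)C(F)(F)F)c1[Si](C)(C)C
A5 | alternative 2 | 5-(benzyloxy)-3-methoxy-4-methyl-1,2-didehydrobenzene | COC1=C(C)C(OCc2ccccc2)=CC#C1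
A6 | alternative 2 | acetic acid | CC(O)=O
A7 | alternative 3 | 1-[3-{[3-acetyl-2,6-bis(benzyloxy)-4-methoxy-5-methylphenyl]methyl}-2,4,6-tris(benzyloxy)-5-{[2,6-bis(benzyloxy)-3-butanoyl-4-methoxy-5-methylphenyl]methyl}phenyl]butan-1-one | CCCC(=O)c1c(OCc2ccccc2)c(Cc2c(OCc3ccccc3)c(C)c(OC)c(C(C)=O)c2OCc2ccccc2)c(OCc2ccccc2)c(Cc2c(OCc3ccccc3)c(C)c(OC)c(C(=O)CCC)c2OCc2ccccc2)c1OCc1ccccc1
A8 | alternative 3 | 1-[2,4,6-tris(benzyloxy)-3-bromo-5-iodophenyl]butan-1-one | CCCC(=O)c1c(OCc2ccccc2)c(Br)c(OCc2ccccc2)c(I)c1OCc1ccccc1
A9 | alternative 3 | {[3-acetyl-2,6-bis(benzyloxy)-4-methoxy-5-methylphenyl]methyl}zinc chloride | CC(=O)c1c(OCc2ccccc2)c(C[Zn]Cl)c(OCc2ccccc2)c(C)c1OC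
A10 | alternative 3 | {[2,6-bis(benzyloxy)-3-butanoyl-4-methoxy-5-methylphenyl]methyl}zinc chloride | CCCC(=O)c1c(OCc2ccccc2)c(C[Zn]Cl)c(OCc2ccccc2)c(C)c1OC
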